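## The problem

Ring atoms of the target are numbered C1(CH3)=C2–C3–C4(CH3)2–C5–C6(O-acyl)–C7–C8(CH3)=C9–C10–C11. Compound numbers are those of the step list.

Compound 31 is a single eleven-membered carbocycle with no ring fusion. It carries two E-trisubstituted alkenes (C1=C2 and C8=C9), a gem-dimethyl carbon (C4) and one stereocentre (C6, S) esterified with (Z)-4-hydroxycinnamic acid. A synthesis has to close a strained medium ring, fix both ring-alkene geometries and set C6, which no other stereocentre can induce. In the finished ring C6 sits between two methylene groups of almost equal size, so late enantioselective reduction of a ring ketone is not a reliable option. C6 is therefore best set early, where its two flanks still differ strongly. The fragile parts are the Z-cinnamate, which drifts to E under light, acid or base (a para-phenoxide lowers the rotation barrier of the Cα=Cβ bond), the ester itself, and the ring diene, which cyclises across the ring under acid. The side chain must therefore come last, under mild Z-selective conditions. The enabling feature is the 1,5-diene C2=C1–C11–C10–C9=C8. The two alkenes flank the C10–C11 bond, which is the retron of a [3,3]-sigmatropic shift. The ring can thus be made by four-carbon expansion of a cycloheptane in which C2 and C8 are bonded, not by end-to-end closure.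

## Retrosynthesis

**Side chain.** The cinnamate Cα=Cβ bond of 31 (via its silyl ether 30) is cut to phosphonoacetate 28 and aldehyde 29. The C6–O acyl bond of 28 is then cut to alcohol 26 and acid 27. Acylating 26 with a preformed Z-cinnamic acid is the neighbouring option, but activation of that acid invites Z/E leakage. Making the alkene on the ester by a Z-selective Horner–Wadsworth–Emmons reaction avoids this. The precursor 26 has lost all aromatic and ester functionality. The forward steps must give Z and must not touch the ring diene.

**C2–H.** Alcohol 26 comes from silyl ether 25, and 25 from enol triflate 24 by exchange of C2–OTf for C2–H. Placing an oxygen on C2 turns the plain 1,5-diene into the product of an oxy-Cope rearrangement, which has a driving force that the all-carbon Cope lacks. The forward reduction must keep the alkene geometry.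

**Ring (key cut).** In 24 the C10–C11 bond is cut and C2–C8 is joined, giving cycloheptanol 21 with an isopropenyl group on the carbinol carbon and a vinyl and a methyl group on the neighbouring quaternary carbon. Against end-to-end closures at C2–C3, C7–C8 or C9–C10, this cut needs no high dilution and forms both ring alkenes in one event. The precursor is a seven-membered ring built from enolate and carbonyl chemistry. The forward reaction requires isopropenyl trans to vinyl. The configuration of these two centres relative to C6 is irrelevant, because both are destroyed.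

**Carbinol.** The bond between the carbinol carbon and the isopropenyl group of 21 is cut to ketone 19 and isopropenylmagnesium bromide 20. This is the simplest access to a tertiary dialkenyl carbinol. The forward addition must occur on the ketone face opposite the vinyl group.

**Quaternary carbon.** The methyl of 19 is removed to give ethylidene enone 17 (deconjugative alkylation of its dienolate). The ethylidene unit is cut to aldol 15, and 15 to enone 12 and acetaldehyde 13. Methyl-then-vinyl is the alternative order, but dehydration of a neopentyl-type secondary alcohol to a vinyl group is harder than the E1cB dehydration used here. The enone 12 fixes where the enolate forms.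

**Ring expansion.** Enone 12 is traced through siloxycyclopropane 10 and silyl enol ether 9 to cyclohexanone 7. The carbon to be inserted lies between the carbonyl and the methylene next to the silyloxy carbon, and it is the very carbon that becomes quaternary. Direct diazoalkane insertion was considered but its regiochemistry depends on two opposing migratory biases. The enol ether route ties the regiochemistry to one enolisation and leaves an enone that directs the next C–C bond.

**Stereocentre and start.** Ketone 7 comes from β-hydroxy ketone 6, and 6 from enone 4 by asymmetric conjugate borylation and oxidation. At this stage the flanks of the future C6 are a carbonyl-bearing and a gem-dimethyl-bearing methylene, which a chiral catalyst can tell apart. Enone 4 comes from dimedone 1 through vinylogous ester 2.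

## Roads not taken

Alternative 1: The cut is C2–C3. Alkenyl iodide A1, which carries a tertiary 3,3-dimethylcyclobutanol, would be treated with Pd(OAc)2, P(t-Bu)3 and Cs2CO3. Oxidative addition, alkoxide exchange and β-carbon elimination open the four-membered ring, and C(sp2)–C(sp3) reductive elimination closes the eleven-membered ring to ketone A2.
- Merits: strain release drives the step, the alkylpalladium intermediate is neopentyl and has no β-hydrogen, both alkenes are made in open-chain form, and the precursor is achiral.
- Weak points: the ring must close from a large palladacycle into a strained ring, and intramolecular examples at this size are lacking. More seriously, A2 has its carbonyl between two near-identical methylenes, so the only stereocentre remains unsolved.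
- Comparison: this road is more convergent and needs no diastereoselective carbonyl addition, and in that respect it is better. The chosen plan sets C6 catalytically at the start and forms the ring by expansion.

Alternative 2: The cut is C7–C8. Epoxy-alkyne A3 would be cyclised with Ni(cod)2, PBu3 and Et3B to alcohol A4, which is identical with 26.
- Merits: one step closes the ring, sets the C8=C9 geometry by syn addition of carbon and hydrogen, and releases the free hydroxyl with configuration taken from an enantiopure epoxide. On paper it is the shortest road and needs no protecting group on C6.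
- Weak points: this coupling is established intermolecularly and for small rings. An eleven-membered closure, an internal alkyne whose ends differ only as methyl and methylene (which decides ring size), and the dilution of an air-sensitive catalyst are all unprecedented in combination.
- Comparison: step economy favours this road. The chosen plan offers a ring-forming step of a well-precedented reaction class, run at normal concentration.

Alternative 3: The cut is C9–C10. Iodo-triene A5 would be hydroborated at its terminal vinyl group with 9-BBN and cyclised with PdCl2(dppf), AsPh3 and Cs2CO3 to silyl ether A6, which is identical with 25.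
- Merits: B-alkyl Suzuki macrocyclisation is the best precedented of the three closures. Both alkenes exist before cyclisation, so their geometry does not depend on a chair preference or on a diastereoselective Grignard addition. In that respect it is superior to the chosen plan.
- Weak points: the ring is closed end-to-end into a strained eleven-membered diene under high dilution, where protodeboronation and oligomerisation compete. The hydroboration must select one alkene of a 1,3-diene next to an alkenyl iodide. A5 itself needs a long linear synthesis.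
- Comparison: the chosen plan accepts one stereochemical risk (the carbinol configuration) in exchange for a cheap cyclic starting material, both alkenes from one step, and no medium-ring cyclisation.

Key step: step 12

Assumption: 13, 20, 27 and 29 are taken as catalogue reagents; the configuration of the two cycloheptane centres of 19 and 21 relative to the silyloxy carbon has no consequence for 24, and the isomer drawn is the one expected.

## Steps

Step 1
Reactants: 1 dimedone (5,5-dimethylcyclohexane-1,3-dione)
Product: 2 3-ethoxy-5,5-dimethylcyclohex-2-en-1-one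
Conditions: EtOH, p-TsOH·H2O (cat.), toluene, reflux, Dean–Stark
Reagents that add atoms: ethanol, CCO
Why: Acid-catalysed O-alkylation of the enol of a cyclic 1,3-diketone (vinylogous ester formation), driven by azeotropic removal of water.

Step 2
Reactants: 2 3-ethoxy-5,5-dimethylcyclohex-2-en-1-one
Product: 4 5,5-dimethylcyclohex-2-en-1-one, via allylic alcohol 3 (not isolated)
Conditions: LiAlH4, Et2O, 0 °C; then 2 M HCl, rt
Reagents that add atoms: water, O (carbonyl oxygen of 4)
Why: 1,2-Hydride reduction of the vinylogous ester, then acid hydrolysis of the enol ether and loss of water from the β-hydroxy ketone, give the transposed enone (reduction–hydrolysis transposition).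

Step 3
Reactants: 4 5,5-dimethylcyclohex-2-en-1-one
Product: 6 (3S)-3-hydroxy-5,5-dimethylcyclohexan-1-one, via boronate ester 5 (not isolated)
Conditions: B2pin2, CuCl (cat.), NaOt-Bu (cat.), 1-[2-(diphenylphosphino)ferrocenyl]ethyldicyclohexylphosphine (cat., the enantiomer that leads to S), MeOH, THF, rt; then NaBO3·4H2O, THF/H2O, rt
Reagents that add atoms: bis(pinacolato)diboron, CC1(C)OB(OC1(C)C)B1OC(C)(C)C(C)(C)O1 (boryl group of 5 only); sodium perborate, [Na+].[Na+].O[B-]1(O)OO[B-](O)(O)OO1 (hydroxyl oxygen of 6)
Why: Copper-catalysed enantioselective conjugate borylation of a cyclic enone; the chiral bisphosphine–copper boryl selects one enone face and so sets the only stereocentre of the target (future C6, S), methanol protonates the copper enolate, and perborate replaces boron by oxygen with retention.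

Step 4
Reactants: 6 (3S)-3-hydroxy-5,5-dimethylcyclohexan-1-one
Product: 7 (3S)-3-(tert-butyldimethylsilyloxy)-5,5-dimethylcyclohexan-1-one
Conditions: TBSCl, imidazole, DMF, rt
Reagents that add atoms: tert-butyldimethylsilyl chloride, CC(C)(C)[Si](C)(C)Cl
Why: Standard silylation of a secondary alcohol; the weak base avoids β-elimination of the β-hydroxy ketone.

Step 5
Reactants: 7 (3S)-3-(tert-butyldimethylsilyloxy)-5,5-dimethylcyclohexan-1-one
Product: 9 tert-butyl{[(1S)-5,5-dimethyl-3-(trimethylsilyloxy)cyclohex-2-en-1-yl]oxy}dimethylsilane, via lithium enolate 8 (not isolated)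
Conditions: LiN(i-Pr)2, Me3SiCl (present from the start), THF, −78 °C; Et3N, pentane work-up
Reagents that add atoms: chlorotrimethylsilane, C[Si](C)(C)Cl; lithium diisopropylamide, CC(C)N([Li])C(C)C (lithium of 8 only)
Why: Kinetic enolisation with in situ silylation; cyclohexanone C6 is flanked by the quaternary carbon and should be deprotonated far more slowly (as in 3,3-dimethylcyclohexanone), so the enolate forms at C2, and the cold internal quench forestalls β-elimination of the silyloxy group.

Step 6
Reactants: 9 tert-butyl{[(1S)-5,5-dimethyl-3-(trimethylsilyloxy)cyclohex-2-en-1-yl]oxy}dimethylsilane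
Product: 10 (5S)-5-(tert-butyldimethylsilyloxy)-3,3-dimethyl-1-(trimethylsilyloxy)bicyclo[4.1.0]heptane (cis-fused, either cyclopropane face)
Conditions: Et2Zn, CH2I2, CH2Cl2, 0 °C → rt
Reagents that add atoms: diiodomethane, ICI
Why: Simmons–Smith cyclopropanation of an electron-rich silyl enol ether; the two new ring-fusion centres are lost again in step 7, so the facial outcome is immaterial.

Step 7
Reactants: 10 (5S)-5-(tert-butyldimethylsilyloxy)-3,3-dimethyl-1-(trimethylsilyloxy)bicyclo[4.1.0]heptane
Product: 12 (4S)-4-(tert-butyldimethylsilyloxy)-6,6-dimethylcyclohept-2-en-1-one, via β-chloro ketone 11 (not isolated)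
Conditions: FeCl3, pyridine, DMF, 0 °C → rt; then NaOAc, MeOH, reflux
Reagents that add atoms: iron trichloride, Cl[Fe](Cl)Cl (chlorine of 11 only)
Why: Oxidative ring expansion of a siloxycyclopropane: one-electron oxidation by FeCl3 cleaves the internal cyclopropane bond to a ring-expanded β-keto radical that takes up chlorine, and acetate-induced E1cB loss of HCl gives the enone; pyridine buffers the Lewis acid to protect the silyl ether.

Step 8
Reactants: 12 (4S)-4-(tert-butyldimethylsilyloxy)-6,6-dimethylcyclohept-2-en-1-one; 13 acetaldehyde
Product: 15 (4R)-4-(tert-butyldimethylsilyloxy)-2-(1-hydroxyethyl)-6,6-dimethylcycloheptan-1-one (diastereomers at C2 and the carbinol carbon), via lithium enolate 14 (not isolated)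
Conditions: LiBH(s-Bu)3, THF, −78 °C; then CH3CHO, −78 °C; NH4Cl (aq)
Reagents that add atoms: acetaldehyde (13), CC=O; lithium tri-sec-butylborohydride, [Li+].CCC(C)[BH-](C(C)CC)C(C)CC (lithium of 14 only)
Why: Conjugate hydride reduction of a β-unsubstituted cyclic enone gives the enolate regiospecifically at C2, which is trapped by acetaldehyde (reductive aldol); both new centres are removed in step 9.

Step 9
Reactants: 15 (4R)-4-(tert-butyldimethylsilyloxy)-2-(1-hydroxyethyl)-6,6-dimethylcycloheptan-1-one
Product: 17 (2E,4S)-4-(tert-butyldimethylsilyloxy)-2-ethylidene-6,6-dimethylcycloheptan-1-one, via mesylate 16 (not isolated)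
Conditions: MsCl, Et3N, CH2Cl2, 0 °C; then DBU, rt
Reagents that add atoms: methanesulfonyl chloride, CS(=O)(=O)Cl (mesyl group of 16 only)
Why: Sulfonylation and E1cB elimination of a β-hydroxy ketone; the exocyclic enone should form as the more stable E isomer, and all diastereomers of 15 converge.

Step 10
Reactants: 17 (2E,4S)-4-(tert-butyldimethylsilyloxy)-2-ethylidene-6,6-dimethylcycloheptan-1-one
Product: 19 (2S,4S)-4-(tert-butyldimethylsilyloxy)-2-ethenyl-2,6,6-trimethylcycloheptan-1-one, via potassium dienolate 18 (not isolated)
Conditions: KOt-Bu, t-BuOH/THF, 0 °C; then MeI, 0 °C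
Reagents that add atoms: iodomethane, CI; potassium tert-butoxide, CC(C)(C)O[K] (potassium of 18 only)
Why: Deconjugative α-alkylation of an α-alkylidene ketone: reversible γ-deprotonation gives the extended dienolate (the α′ methylene is neopentyl and hindered), which is methylated at the α-carbon to create the quaternary centre; attack on the convex face, cis to the pseudo-equatorial silyloxy group, is expected, and the C2 epimer would converge at 24 as well.

Step 11
Reactants: 19 (2S,4S)-4-(tert-butyldimethylsilyloxy)-2-ethenyl-2,6,6-trimethylcycloheptan-1-one; 20 isopropenylmagnesium bromide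
Product: 21 (1R,2S,4S)-4-(tert-butyldimethylsilyloxy)-2-ethenyl-2,6,6-trimethyl-1-(prop-1-en-2-yl)cycloheptan-1-ol
Conditions: 20, CeCl3 (anhydrous), THF, −78 → 0 °C; NH4Cl (aq)
Reagents that add atoms: isopropenylmagnesium bromide (20), C=C(C)[Mg]Br
Why: Organocerium 1,2-addition to a hindered, enolisable ketone; the nucleophile should enter anti to the vinyl group, which lies perpendicular to the carbonyl plane as the effectively larger α-substituent, placing isopropenyl trans to vinyl and cis to methyl; the cis-dialkenyl isomer, if formed, is removed by chromatography.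

Step 12
Reactants: 21 (1R,2S,4S)-4-(tert-butyldimethylsilyloxy)-2-ethenyl-2,6,6-trimethyl-1-(prop-1-en-2-yl)cycloheptan-1-ol
Product: 24 (1Z,5E,8S)-8-(tert-butyldimethylsilyloxy)-2,6,10,10-tetramethylcycloundeca-1,5-dien-1-yl trifluoromethanesulfonate, via potassium alkoxide 22 (not isolated), via potassium enolate 23 (not isolated)
Conditions: KH, 18-crown-6, THF, 0 → 50 °C; then PhNTf2, −78 → 0 °C
Reagents that add atoms: N-phenylbis(trifluoromethanesulfonimide), O=S(=O)(N(c1ccccc1)S(=O)(=O)C(F)(F)F)C(F)(F)F; potassium hydride, [K+].[H-] (potassium of 22 and 23 only)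
Why: KH with 18-crown-6 gives the free potassium alkoxide 22, whose oxyanion weakens the adjacent C2–C8 bond and accelerates the [3,3] shift (anionic oxy-Cope rearrangement; closest precedent: four-carbon ring expansion of 1,2-dialkenylcycloalkanols with enolate trapping). The six atoms C11=C1–C2–C8–C9=C10 adopt a chair in which C10–C11 forms as C2–C8 breaks, so the eleven-membered ring arises by ring expansion through a six-centre pericyclic transition state and not by end-to-end cyclisation. No stereocentre is created: C2 and C8 are destroyed and C6 is untouched. The two alkene geometries are set by the chair, because with isopropenyl trans to vinyl both cycloheptane bonds (C2–C3 and C8–C7) are pseudo-equatorial, which puts C3 trans to C11 across C1=C2 and C7 trans to C10 across C8=C9. Formation of the delocalised enolate 23 makes the expansion irreversible and places the enolate specifically at C1=C2, so O-sulfonylation with PhNTf2 fixes both position and geometry of that alkene. The step needs chair over boat and [3,3] over [1,3] shift or fragmentation; the trans arrangement and the crown-separated ion pair should secure both. The silyl ether is trans to the alkoxide and cannot migrate to it.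

Step 13
Reactants: 24 (1Z,5E,8S)-8-(tert-butyldimethylsilyloxy)-2,6,10,10-tetramethylcycloundeca-1,5-dien-1-yl trifluoromethanesulfonate
Product: 25 tert-butyldimethyl{[(1S,3E,7E)-3,7,10,10-tetramethylcycloundeca-3,7-dien-1-yl]oxy}silane
Conditions: Pd(OAc)2 (cat.), PPh3 (cat.), HCO2H, n-Bu3N, DMF, 60 °C
Reagents that add atoms: none
Why: Palladium-catalysed formate reduction of an enol triflate: oxidative addition to zerovalent palladium, decarboxylation of the formate to a hydride and reductive elimination replace OTf by H with retention of geometry; fast hydride transfer should outrun any transannular insertion into the hindered C8=C9 alkene.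

Step 14
Reactants: 25 tert-butyldimethyl{[(1S,3E,7E)-3,7,10,10-tetramethylcycloundeca-3,7-dien-1-yl]oxy}silane
Product: 26 (1S,3E,7E)-3,7,10,10-tetramethylcycloundeca-3,7-dien-1-ol
Conditions: n-Bu4NF, THF, rt
Reagents that add atoms: none
Why: Fluoride cleavage of a secondary silyl ether under non-acidic conditions, which spares the acid-sensitive ring diene.

Step 15
Reactants: 26 (1S,3E,7E)-3,7,10,10-tetramethylcycloundeca-3,7-dien-1-ol; 27 (diphenoxyphosphoryl)acetic acid
Product: 28 (1S,3E,7E)-3,7,10,10-tetramethylcycloundeca-3,7-dien-1-yl 2-(diphenoxyphosphoryl)acetate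
Conditions: 27, EDC·HCl, DMAP (cat.), CH2Cl2, 0 °C → rt
Reagents that add atoms: (diphenoxyphosphoryl)acetic acid (27), OC(=O)CP(=O)(Oc1ccccc1)Oc1ccccc1
Why: Carbodiimide/DMAP (Steglich) esterification of a secondary alcohol; C6 is not involved in bond breaking and keeps its configuration.

Step 16
Reactants: 28 (1S,3E,7E)-3,7,10,10-tetramethylcycloundeca-3,7-dien-1-yl 2-(diphenoxyphosphoryl)acetate; 29 4-(tert-butyldimethylsilyloxy)benzaldehyde
Product: 30 (1S,3E,7E)-3,7,10,10-tetramethylcycloundeca-3,7-dien-1-yl (2Z)-3-[4-(tert-butyldimethylsilyloxy)phenyl]prop-2-enoate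
Conditions: NaH, THF, 0 °C; then 29, −78 → −20 °C, dark
Reagents that add atoms: 4-(tert-butyldimethylsilyloxy)benzaldehyde (29), O=Cc1ccc(O[Si](C)(C)C(C)(C)C)cc1
Why: Z-selective Horner–Wadsworth–Emmons olefination with a diaryl phosphonoacetate: the electron-poor aryloxy groups make elimination from the kinetically formed adduct faster than its equilibration, which gives the Z-cinnamate with aromatic aldehydes.

Step 17
Reactants: 30 (1S,3E,7E)-3,7,10,10-tetramethylcycloundeca-3,7-dien-1-yl (2Z)-3-[4-(tert-butyldimethylsilyloxy)phenyl]prop-2-enoate
Product: 31 (1S,3E,7E)-3,7,10,10-tetramethylcycloundeca-3,7-dien-1-yl (2Z)-3-(4-hydroxyphenyl)prop-2-enoate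
Conditions: n-Bu4NF, AcOH, THF, 0 °C, dark
Reagents that add atoms: none
Why: Buffered fluoride cleavage of the aryl silyl ether; acetic acid keeps the phenol protonated, so the phenoxide that would allow Z-to-E rotation does not build up, and the ester and ring diene are untouched.

## Compound list

1 | dimedone (5,5-dimethylcyclohexane-1,3-dione) | CC1(C)CC(=O)CC(=O)C1 | starting material
2 | 3-ethoxy-5,5-dimethylcyclohex-2-en-1-one | CCOC1=CC(=O)CC(C)(C)C1 | intermediate
3 | 3-ethoxy-5,5-dimethylcyclohex-2-en-1-ol (racemic) | CCOC1=CC(O)CC(C)(C)C1 | intermediate (not isolated)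
4 | 5,5-dimethylcyclohex-2-en-1-one | O=C1C=CCC(C)(C)C1 | intermediate
5 | (3S)-5,5-dimethyl-3-(4,4,5,5-tetramethyl-1,3,2-dioxaborolan-2-yl)cyclohexan-1-one | O=C1CC(C)(C)C[C@H](B2OC(C)(C)C(C)(C)O2)C1 | intermediate (not isolated)
6 | (3S)-3-hydroxy-5,5-dimethylcyclohexan-1-one | O=C1CC(C)(C)C[C@H](O)C1 | intermediate
7 | (3S)-3-(tert-butyldimethylsilyloxy)-5,5-dimethylcyclohexan-1-one | O=C1CC(C)(C)C[C@H](O[Si](C)(C)C(C)(C)C)C1 | intermediate
8 | lithium (3S)-3-(tert-butyldimethylsilyloxy)-5,5-dimethylcyclohex-1-en-1-olate | CC1(C)C[C@H](O[Si](C)(C)C(C)(C)C)C=C(O[Li])C1 | intermediate (not isolated)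
9 | tert-butyl{[(1S)-5,5-dimethyl-3-(trimethylsilyloxy)cyclohex-2-en-1-yl]oxy}dimethylsilane | CC1(C)C[C@H](O[Si](C)(C)C(C)(C)C)C=C(O[Si](C)(C)C)C1 | intermediate
10 | (5S)-5-(tert-butyldimethylsilyloxy)-3,3-dimethyl-1-(trimethylsilyloxy)bicyclo[4.1.0]heptane (cis-fused, either cyclopropane face) | C[Si](C)(C)OC12CC(C)(C)C[C@H](O[Si](C)(C)C(C)(C)C)C1C2 | intermediate
11 | (4S)-4-(tert-butyldimethylsilyloxy)-3-chloro-6,6-dimethylcycloheptan-1-one (either C3 epimer) | O=C1CC(C)(C)C[C@H](O[Si](C)(C)C(C)(C)C)C(Cl)C1 | intermediate (not isolated)
12 | (4S)-4-(tert-butyldimethylsilyloxy)-6,6-dimethylcyclohept-2-en-1-one | O=C1CC(C)(C)C[C@H](O[Si](C)(C)C(C)(C)C)C=C1 | intermediate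
13 | acetaldehyde | CC=O | starting material
14 | lithium (4R)-4-(tert-butyldimethylsilyloxy)-6,6-dimethylcyclohept-1-en-1-olate | CC1(C)C[C@H](O[Si](C)(C)C(C)(C)C)CC=C(O[Li])C1 | intermediate (not isolated)
15 | (4R)-4-(tert-butyldimethylsilyloxy)-2-(1-hydroxyethyl)-6,6-dimethylcycloheptan-1-one (diastereomers at C2 and the carbinol carbon) | O=C1CC(C)(C)C[C@H](O[Si](C)(C)C(C)(C)C)CC1C(C)O | intermediate
16 | (4R)-4-(tert-butyldimethylsilyloxy)-2-[1-(methanesulfonyloxy)ethyl]-6,6-dimethylcycloheptan-1-one | O=C1CC(C)(C)C[C@H](O[Si](C)(C)C(C)(C)C)CC1C(C)OS(C)(=O)=O | intermediate (not isolated)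
17 | (2E,4S)-4-(tert-butyldimethylsilyloxy)-2-ethylidene-6,6-dimethylcycloheptan-1-one | O=C1CC(C)(C)C[C@H](O[Si](C)(C)C(C)(C)C)C/C1=C\C | intermediate
18 | potassium (4S)-4-(tert-butyldimethylsilyloxy)-2-ethenyl-6,6-dimethylcyclohept-1-en-1-olate | CC1(C)C[C@H](O[Si](C)(C)C(C)(C)C)CC(C=C)=C(O[K])C1 | intermediate (not isolated)
19 | (2S,4S)-4-(tert-butyldimethylsilyloxy)-2-ethenyl-2,6,6-trimethylcycloheptan-1-one (methyl cis to silyloxy) | O=C1CC(C)(C)C[C@H](O[Si](C)(C)C(C)(C)C)C[C@@]1(C)C=C | intermediate
20 | isopropenylmagnesium bromide | C=C(C)[Mg]Br | starting material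
21 | (1R,2S,4S)-4-(tert-butyldimethylsilyloxy)-2-ethenyl-2,6,6-trimethyl-1-(prop-1-en-2-yl)cycloheptan-1-ol (isopropenyl trans to vinyl; hydroxyl trans to silyloxy) | C=C(C)[C@]1(O)CC(C)(C)C[C@H](O[Si](C)(C)C(C)(C)C)C[C@@]1(C)C=C | intermediate
22 | potassium (1R,2S,4S)-4-(tert-butyldimethylsilyloxy)-2-ethenyl-2,6,6-trimethyl-1-(prop-1-en-2-yl)cycloheptan-1-olate | C=C(C)[C@]1(O[K])CC(C)(C)C[C@H](O[Si](C)(C)C(C)(C)C)C[C@@]1(C)C=C | intermediate (not isolated)
23 | potassium (1Z,5E,8S)-8-(tert-butyldimethylsilyloxy)-2,6,10,10-tetramethylcycloundeca-1,5-dien-1-olate | C/C1=C(/O[K])CC(C)(C)C[C@H](O[Si](C)(C)C(C)(C)C)C/C(C)=C/CC1 | intermediate (not isolated)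
24 | (1Z,5E,8S)-8-(tert-butyldimethylsilyloxy)-2,6,10,10-tetramethylcycloundeca-1,5-dien-1-yl trifluoromethanesulfonate | C/C1=C(/OS(=O)(=O)C(F)(F)F)CC(C)(C)C[C@H](O[Si](C)(C)C(C)(C)C)C/C(C)=C/CC1 | intermediate
25 | tert-butyldimethyl{[(1S,3E,7E)-3,7,10,10-tetramethylcycloundeca-3,7-dien-1-yl]oxy}silane | C/C1=C\CC(C)(C)C[C@H](O[Si](C)(C)C(C)(C)C)C/C(C)=C/CC1 | intermediate
26 | (1S,3E,7E)-3,7,10,10-tetramethylcycloundeca-3,7-dien-1-ol | C/C1=C\CC(C)(C)C[C@H](O)C/C(C)=C/CC1 | intermediate
27 | (diphenoxyphosphoryl)acetic acid | OC(=O)CP(=O)(Oc1ccccc1)Oc1ccccc1 | starting material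
28 | (1S,3E,7E)-3,7,10,10-tetramethylcycloundeca-3,7-dien-1-yl 2-(diphenoxyphosphoryl)acetate | C/C1=C\CC(C)(C)C[C@H](OC(=O)CP(=O)(Oc2ccccc2)Oc2ccccc2)C/C(C)=C/CC1 | intermediate
29 | 4-(tert-butyldimethylsilyloxy)benzaldehyde | O=Cc1ccc(O[Si](C)(C)C(C)(C)C)cc1 | starting material
30 | (1S,3E,7E)-3,7,10,10-tetramethylcycloundeca-3,7-dien-1-yl (2Z)-3-[4-(tert-butyldimethylsilyloxy)phenyl]prop-2-enoate | C/C1=C\CC(C)(C)C[C@H](OC(=O)/C=C\c2ccc(O[Si](C)(C)C(C)(C)C)cc2)C/C(C)=C/CC1 | intermediate
31 | (1S,3E,7E)-3,7,10,10-tetramethylcycloundeca-3,7-dien-1-yl (2Z)-3-(4-hydroxyphenyl)prop-2-enoate | C/C1=C\CC(C)(C)C[C@H](OC(=O)/C=C\c2ccc(O)cc2)C/C(C)=C/CC1 | target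

## Step count and least certain steps

Total: 17 steps. Longest linear sequence: 17 steps from dimedone 1 (13, 20, 27 and 29 are purchased).

**Step 12 (key step).** What may go wrong: heterolytic fragmentation of the alkoxide and [1,3] recombination, or passage through a boat, either of which erodes alkene geometry or ring size. Fallback (neutral thermal siloxy-Cope): from 21, silylation (Me3SiOTf, 2,6-lutidine) gives the trimethylsilyl ether F1. Heating F1 in a sealed tube (toluene, about 200 °C) should effect the same [3,3] shift without any anion and give the ring-expanded silyl enol ether F2. MeLi cleaves F2 to the lithium enolate F3, which PhNTf2 converts into 24, where the route resumes.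

**Step 11.** What may go wrong: poor or reversed facial selectivity in the carbonyl addition, so that the isomer with isopropenyl cis to vinyl predominates; that isomer cannot reach the E,E ring through a chair. Fallback (isopropenyl built in two steps from a slimmer nucleophile): from 19, HC≡CMgBr with CeCl3 gives the ethynyl carbinol F4. The rod-shaped acetylide responds to torsional and not to steric bias and offers an independent facial preference. Zirconium-catalysed methylalumination of the terminal alkyne (AlMe3, Cp2ZrCl2; then H2O) puts methyl on the internal carbon and returns 21.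

**Step 5.** What may go wrong: loss of regiocontrol in the enolisation (deprotonation at C6), or β-elimination of the silyloxy group from the C2 enolate. Fallback (homologation by 1,2-shift instead of enolisation): from 7, Me3SiCHN2 with BF3·OEt2 inserts a carbon next to the carbonyl. The outcome is then governed by migratory aptitude, and the neopentyl C6 is the poorer migrating group. This gives the α-silyl ketone F5 and, after K2CO3/MeOH, the saturated cycloheptanone F6. Kinetic enolisation of F6 (LiN(i-Pr)2, −78 °C), which again avoids the methylene next to the quaternary carbon, and addition of 13 return 15.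

**Step 8.** What may go wrong: carbonyl (1,2-) reduction competing with conjugate reduction, because the β-carbon is flanked by the silyloxy group. Fallback (separate saturation and enolisation): from 12, hydrogenation (H2, Pd/C, EtOAc) gives the saturated ketone F7 (the same structure as F6). LiN(i-Pr)2 at −78 °C and then 13 return 15.

**Step 10.** What may go wrong: competing deprotonation at the α′ methylene, O-methylation, or a second methylation. Fallback (reductive generation of the same dienolate): from 12, I2/pyridine gives the 2-iodo enone F8. Suzuki–Miyaura coupling with potassium vinyltrifluoroborate (PdCl2(dppf), Cs2CO3) gives the 2-vinyl enone F9, used at once because it can dimerise. Conjugate reduction with LiBH(s-Bu)3 can only give the lithium dienolate F10, which MeI alkylates at the α-carbon to return 19.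

**Step 17.** What may go wrong: Z-to-E isomerisation of the cinnamate through the phenoxide during fluoride treatment, or acyl cleavage. Fallback (phenol protecting group removed under neutral conditions): from 28, the olefination of step 16 is run with 4-(allyloxy)benzaldehyde to give the allyl ether F11. Pd(PPh3)4 with morpholine removes the allyl group without base or fluoride and returns 31.

## Further compounds

F1 | step 12 | {[(1R,2S,4S)-4-(tert-butyldimethylsilyloxy)-2-ethenyl-2,6,6-trimethyl-1-(prop-1-en-2-yl)cycloheptyl]oxy}trimethylsilane | C=C(C)[C@]1(O[Si](C)(C)C)CC(C)(C)C[C@H](O[Si](C)(C)C(C)(C)C)C[C@@]1(C)C=C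
F2 | step 12 | tert-butyldimethyl{[(1S,3E,7Z)-3,7,10,10-tetramethyl-8-(trimethylsilyloxy)cycloundeca-3,7-dien-1-yl]oxy}silane | C/C1=C(/O[Si](C)(C)C)CC(C)(C)C[C@H](O[Si](C)(C)C(C)(C)C)C/C(C)=C/CC1
F3 | step 12 | lithium (1Z,5E,8S)-8-(tert-butyldimethylsilyloxy)-2,6,10,10-tetramethylcycloundeca-1,5-dien-1-olate | C/C1=C(/O[Li])CC(C)(C)C[C@H](O[Si](C)(C)C(C)(C)C)C/C(C)=C/CC1
F4 | step 11 | (1R,2S,4S)-4-(tert-butyldimethylsilyloxy)-2-ethenyl-1-ethynyl-2,6,6-trimethylcycloheptan-1-ol | C#C[C@]1(O)CC(C)(C)C[C@H](O[Si](C)(C)C(C)(C)C)C[C@@]1(C)C=C
F5 | step 5 | (4S)-4-(tert-butyldimethylsilyloxy)-6,6-dimethyl-2-(trimethylsilyl)cycloheptan-1-one (either C2 epimer) | O=C1CC(C)(C)C[C@H](O[Si](C)(C)C(C)(C)C)CC1[Si](C)(C)C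
F6 | step 5 | (4R)-4-(tert-butyldimethylsilyloxy)-6,6-dimethylcycloheptan-1-one | O=C1CC(C)(C)C[C@H](O[Si](C)(C)C(C)(C)C)CC1
F7 | step 8 | (4R)-4-(tert-butyldimethylsilyloxy)-6,6-dimethylcycloheptan-1-one | O=C1CC(C)(C)C[C@H](O[Si](C)(C)C(C)(C)C)CC1
F8 | step 10 | (4S)-4-(tert-butyldimethylsilyloxy)-2-iodo-6,6-dimethylcyclohept-2-en-1-one | O=C1CC(C)(C)C[C@H](O[Si](C)(C)C(C)(C)C)C=C1I
F9 | step 10 | (4S)-4-(tert-butyldimethylsilyloxy)-2-ethenyl-6,6-dimethylcyclohept-2-en-1-one | O=C1CC(C)(C)C[C@H](O[Si](C)(C)C(C)(C)C)C=C1C=C
F10 | step 10 | lithium (4S)-4-(tert-butyldimethylsilyloxy)-2-ethenyl-6,6-dimethylcyclohept-1-en-1-olate | CC1(C)C[C@H](O[Si](C)(C)C(C)(C)C)CC(C=C)=C(O[Li])C1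
F11 | step 17 | (1S,3E,7E)-3,7,10,10-tetramethylcycloundeca-3,7-dien-1-yl (2Z)-3-[4-(prop-2-en-1-yloxy)phenyl]prop-2-enoate | C/C1=C\CC(C)(C)C[C@H](OC(=O)/C=C\c2ccc(OCC=C)cc2)C/C(C)=C/CC1
A1 | alternative 1 | 1-[(2E,6E)-7-iodo-2,6-dimethylhepta-2,6-dien-1-yl]-3,3-dimethylcyclobutan-1-ol | OC1(C/C(C)=C/CC/C(C)=C/I)CC(C)(C)C1
A2 | alternative 1 | (3E,7E)-3,7,10,10-tetramethylcycloundeca-3,7-dien-1-one | C/C1=C\CC(C)(C)CC(=O)C/C(C)=C/CC1
A3 | alternative 2 | (2S)-2-[(4E)-2,2,5-trimethyldec-4-en-8-yn-1-yl]oxirane | CC#CCC/C(C)=C/CC(C)(C)C[C@H]1CO1
A4 | alternative 2 | (1S,3E,7E)-3,7,10,10-tetramethylcycloundeca-3,7-dien-1-ol | C/C1=C\CC(C)(C)C[C@H](O)C/C(C)=C/CC1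
A5 | alternative 3 | tert-butyl{[(1E,4S,8E)-1-iodo-2,6,6,9-tetramethylundeca-1,8,10-trien-4-yl]oxy}dimethylsilane | C=C/C(C)=C/CC(C)(C)C[C@H](O[Si](C)(C)C(C)(C)C)C/C(C)=C/I
A6 | alternative 3 | tert-butyldimethyl{[(1S,3E,7E)-3,7,10,10-tetramethylcycloundeca-3,7-dien-1-yl]oxy}silane | C/C1=C\CC(C)(C)C[C@H](O[Si](C)(C)C(C)(C)C)C/C(C)=C/CC1
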